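**Strategy.** The indoxyl is cut at the two bonds that tie its unsubstituted benzo ring to the hetero ring: N1–C7a and C3–C3a. Because that ring is attached only through this ortho pair of carbons, it maps onto benzyne, and the remaining N1–C2–C3 unit maps onto an N-sulfonyl α,α-bis(indol-3-yl)glycine ester whose quaternary carbon becomes C2. One fluoride-triggered operation adds the sulfonamide nitrogen to benzyne and closes the five-membered ring by attack of the resulting aryl anion on the ester, forming both bonds and the C3 ketone. The precursor is ethyl 2,2-bis(1-Boc-indol-3-yl)-2-(tosylamino)acetate, reached in three steps from a commercial indolylglyoxylate.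

Key step: step 4

**Remarks on the chemistry.**
- The target has no stereocentre, because C2 carries two identical indol-3-yl groups. The C=N geometry of the ketimine is left undefined, since it is lost in step 2.
- Tosyl is kept on the glycine nitrogen. It is acidic enough for CsF, it has no α-hydrogen that could quench the aryl anion, and it is too electron-rich for a Truce–Smiles shift, which argues against nitrobenzenesulfonyl groups.
- Boc on both indole nitrogens blocks indole N-arylation and removes N–H proton sources. It also stops the indole from expelling the sulfonamide nitrogen from C2 through an alkylideneindolenine.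
- For the last reason the sulfonyl group is removed before the Boc groups, by aprotic electron transfer, and base is admitted only afterwards.

**Route**

Step 1
Reactants: 1 ethyl 2-(1H-indol-3-yl)-2-oxoacetate; 2 4-methylbenzenesulfonamide
Product: 3 ethyl 2-(1H-indol-3-yl)-2-(tosylimino)acetate
Conditions: TiCl4 (0.6 equiv), Et3N (3 equiv), CH2Cl2, 0 °C to reflux; Celite filtration, used crude
Reagents that add atoms: none
Why: TiCl4/Et3N-mediated ketone–sulfonamide condensation, in which chelation of titanium by the 1,2-dicarbonyl unit should offset the vinylogous-amide deactivation of the 3-acylindole carbonyl so that the titanium-bound sulfonamide adds and eliminates to the N-sulfonyl ketimine.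

Step 2
Reactants: 3 ethyl 2-(1H-indol-3-yl)-2-(tosylimino)acetate; 4 indole
Product: 5 ethyl 2,2-bis(1H-indol-3-yl)-2-(tosylamino)acetate
Conditions: (PhO)2P(O)OH (10 mol%), 4 (1.05 equiv), CH2Cl2, 0 °C to rt
Reagents that add atoms: none
Why: Brønsted-acid-catalysed aza-Friedel–Crafts addition, in which the protonated sulfonyl ketimine, stabilised by the indole already attached, is attacked by C3 of the second indole to give the quaternary carbon, which is not a stereocentre because its two indolyl groups are identical.

Step 3
Reactants: 5 ethyl 2,2-bis(1H-indol-3-yl)-2-(tosylamino)acetate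
Product: 6 ethyl 2,2-bis(1-Boc-indol-3-yl)-2-(tosylamino)acetate
Conditions: Boc2O (2.2 equiv), DMAP (10 mol%), MeCN, rt
Reagents that add atoms: di-tert-butyl dicarbonate, CC(C)(C)OC(=O)OC(=O)OC(C)(C)C
Why: DMAP-catalysed N-acylation with Boc2O, which should take place at the two unhindered indole nitrogens and leave the sulfonamide N–H untouched because that nitrogen sits on a fully substituted carbon flanked by two indolyl groups and an ester.

Step 4
Reactants: 6 ethyl 2,2-bis(1-Boc-indol-3-yl)-2-(tosylamino)acetate; 7 2-(trimethylsilyl)phenyl trifluoromethanesulfonate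
Product: 9 1-tosyl-2,2-bis(1-Boc-indol-3-yl)indolin-3-one, via benzyne 8 (not isolated)
Conditions: CsF (3 equiv), dry MeCN, rt, slow addition of 7 (1.5 equiv)
Reagents that add atoms: none
Why: Fluoride attacks silicon in 7 and triflate leaves to give benzyne 8; the cesium sulfonamide of 6 adds to it to form N1–C7a, and the aryl anion left on the neighbouring carbon attacks the ethyl ester and expels ethoxide to form C3–C3a and the ketone. The closest known reaction type is the aryne annulation of N-sulfonyl α-amino esters to N-sulfonyl indolin-3-ones, that is, aryne N-arylation followed by intramolecular anionic acylation. The only ring formed, the five-membered ring of the indoxyl, closes in a 5-exo-trig mode at the ester carbonyl, and the quaternary C2 should favour this by holding ester and aryl anion close together. No stereocentre is created, since C2 carries two identical indolyl groups, and the symmetry of benzyne removes any regiochemical question. The step needs N-arylation at the sulfonamide alone and acylation rather than protonation of the aryl anion: the Boc groups leave the sulfonamide as the only N–H, the solvent is aprotic, and each ethoxide released should be consumed by deprotonating the next sulfonamide, so that only ethanol, a poor competitor for an ester five atoms away, is present. Tosyl is retained because it has no α-hydrogen and is not electron-poor enough for a Truce–Smiles shift of the aryl anion onto the sulfonyl arene.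

Step 5
Reactants: 9 1-tosyl-2,2-bis(1-Boc-indol-3-yl)indolin-3-one
Product: 11 2,2-bis(1H-indol-3-yl)indolin-3-one (2,2-bis(3'-indolyl)indoxyl), via N1-H bis-Boc indoxyl 10 (not isolated)
Conditions: SmI2 (2.2 equiv), THF, −78 to 0 °C; then NaOMe (excess), MeOH, rt
Reagents that add atoms: none
Why: Single-electron reductive N-desulfonylation followed by base-catalysed methanolysis of the indole carbamates: electron transfer into the aryl ketone should give a radical anion that expels the sulfonyl group from N1 (the N–S bond is β to C7a and out of the ring plane, whereas the C2–N1 bond lies in the nodal plane) to leave the conjugated indoxyl aza-enolate, and methoxide is added only after the sulfonamide is gone, so a free indole nitrogen never coexists with a sulfonanilide leaving group on C2.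

**Compound list**

1 | ethyl 2-(1H-indol-3-yl)-2-oxoacetate | CCOC(=O)C(=O)c1c[nH]c2ccccc12 | starting material
2 | 4-methylbenzenesulfonamide | Cc1ccc(cc1)S(N)(=O)=O | starting material
3 | ethyl 2-(1H-indol-3-yl)-2-(tosylimino)acetate (C=N geometry undefined) | CCOC(=O)C(=NS(=O)(=O)c1ccc(C)cc1)c1c[nH]c2ccccc12 | intermediate
4 | indole | c1ccc2[nH]ccc2c1 | starting material
5 | ethyl 2,2-bis(1H-indol-3-yl)-2-(tosylamino)acetate | CCOC(=O)C(NS(=O)(=O)c1ccc(C)cc1)(c1c[nH]c2ccccc12)c1c[nH]c2ccccc12 | intermediate
6 | ethyl 2,2-bis(1-Boc-indol-3-yl)-2-(tosylamino)acetate | CCOC(=O)C(NS(=O)(=O)c1ccc(C)cc1)(c1cn(C(=O)OC(C)(C)C)c2ccccc12)c1cn(C(=O)OC(C)(C)C)c2ccccc12 | intermediate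
7 | 2-(trimethylsilyl)phenyl trifluoromethanesulfonate | C[Si](C)(C)c1ccccc1OS(=O)(=O)C(F)(F)F | starting material
8 | benzyne | C1#CC=CC=C1 | intermediate
9 | 1-tosyl-2,2-bis(1-Boc-indol-3-yl)indolin-3-one | Cc1ccc(cc1)S(=O)(=O)N1c2ccccc2C(=O)C1(c1cn(C(=O)OC(C)(C)C)c2ccccc12)c1cn(C(=O)OC(C)(C)C)c2ccccc12 | intermediate
10 | 2,2-bis(1-Boc-indol-3-yl)indolin-3-one | O=C1c2ccccc2NC1(c1cn(C(=O)OC(C)(C)C)c2ccccc12)c1cn(C(=O)OC(C)(C)C)c2ccccc12 | intermediate
11 | 2,2-bis(1H-indol-3-yl)indolin-3-one (2,2-bis(3'-indolyl)indoxyl) | O=C1c2ccccc2NC1(c1c[nH]c2ccccc12)c1c[nH]c2ccccc12 | target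

**Totals**

Total step count: 5. Longest linear sequence: 5 steps (1 → 3 → 5 → 6 → 9 → 11).

**Steps most likely to fail**

1. Step 4. The ortho aryl anion may be protonated before it reaches the ester, or the congested sulfonamide anion may capture benzyne too slowly, so that aryne self-consumption takes over. The fallback sets out from 1 and comes back at 10; it brings in N1–C7a with an aniline and makes only C3–C3a by anionic acylation. Compound 1 would be condensed with 2-iodoaniline (TiCl4, Et3N, CH2Cl2) to ethyl 2-[(2-iodophenyl)imino]-2-(1H-indol-3-yl)acetate F1. Indole 4 would be added under the acid catalysis of step 2 to give ethyl 2-[(2-iodophenyl)amino]-2,2-bis(1H-indol-3-yl)acetate F2. Both indole nitrogens would be capped (Boc2O, DMAP, MeCN) to give ethyl 2,2-bis(1-Boc-indol-3-yl)-2-[(2-iodophenyl)amino]acetate F3. Treatment with iPrMgCl·LiCl (2.2 equiv, THF, −40 °C to rt) should first remove the aniline proton and then effect iodine–magnesium exchange, and the arylmagnesium should close onto the ester to give 10, which would then be methanolysed as in the second stage of step 5. No sulfonyl group has to be removed on this path.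

2. Step 1. The condensation may stall because the 3-acylindole carbonyl behaves as a vinylogous amide, the more so once Et3N has removed the indole proton. The fallback sets out from 1 and comes back at 6; it takes away the donor character of the indole before the condensation. Compound 1 would be protected (Boc2O, DMAP, MeCN) to ethyl 2-(1-Boc-indol-3-yl)-2-oxoacetate F4, whose ketone is an ordinary aryl glyoxylate carbonyl. Condensation with 2 (TiCl4, Et3N, CH2Cl2, 0 °C) should give ethyl 2-(1-Boc-indol-3-yl)-2-(tosylimino)acetate F5. Acid-catalysed addition of indole 4 should give racemic ethyl 2-(1-Boc-indol-3-yl)-2-(1H-indol-3-yl)-2-(tosylamino)acetate F6, and a second Boc protection (Boc2O, DMAP) would rejoin the route at 6.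

3. Step 5. The C3 ketone may be reduced or pinacol-coupled before the N–S bond fragments, or the fragmentation may be incomplete. The fallback sets out from 9 and comes back at 10; it takes the ketone out of play during the reductive cleavage. The ketone of 9 would be reduced (NaBH4, THF/MeOH, 0 °C) to racemic 1-tosyl-2,2-bis(1-Boc-indol-3-yl)indolin-3-ol F7. The sulfonamide would be cleaved with Na/naphthalene (THF, −78 °C) to racemic 2,2-bis(1-Boc-indol-3-yl)indolin-3-ol F8. The benzylic alcohol would be reoxidised with activated MnO2 (CH2Cl2, rt) to 10, which would then be methanolysed as in the second stage of step 5.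

**Further compounds**

F1 | step 4 | ethyl 2-[(2-iodophenyl)imino]-2-(1H-indol-3-yl)acetate | CCOC(=O)C(=Nc1ccccc1I)c1c[nH]c2ccccc12
F2 | step 4 | ethyl 2-[(2-iodophenyl)amino]-2,2-bis(1H-indol-3-yl)acetate | CCOC(=O)C(Nc1ccccc1I)(c1c[nH]c2ccccc12)c1c[nH]c2ccccc12
F3 | step 4 | ethyl 2,2-bis(1-Boc-indol-3-yl)-2-[(2-iodophenyl)amino]acetate | CCOC(=O)C(Nc1ccccc1I)(c1cn(C(=O)OC(C)(C)C)c2ccccc12)c1cn(C(=O)OC(C)(C)C)c2ccccc12
F4 | step 1 | ethyl 2-(1-Boc-indol-3-yl)-2-oxoacetate | CCOC(=O)C(=O)c1cn(C(=O)OC(C)(C)C)c2ccccc12
F5 | step 1 | ethyl 2-(1-Boc-indol-3-yl)-2-(tosylimino)acetate | CCOC(=O)C(=NS(=O)(=O)c1ccc(C)cc1)c1cn(C(=O)OC(C)(C)C)c2ccccc12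
F6 | step 1 | ethyl 2-(1-Boc-indol-3-yl)-2-(1H-indol-3-yl)-2-(tosylamino)acetate (racemic) | CCOC(=O)C(NS(=O)(=O)c1ccc(C)cc1)(c1c[nH]c2ccccc12)c1cn(C(=O)OC(C)(C)C)c2ccccc12
F7 | step 5 | 1-tosyl-2,2-bis(1-Boc-indol-3-yl)indolin-3-ol (racemic) | Cc1ccc(cc1)S(=O)(=O)N1c2ccccc2C(O)C1(c1cn(C(=O)OC(C)(C)C)c2ccccc12)c1cn(C(=O)OC(C)(C)C)c2ccccc12
F8 | step 5 | 2,2-bis(1-Boc-indol-3-yl)indolin-3-ol (racemic) | OC1c2ccccc2NC1(c1cn(C(=O)OC(C)(C)C)c2ccccc12)c1cn(C(=O)OC(C)(C)C)c2ccccc12
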